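The target is cut at the stilbene (C5 of ring A to C6 of ring B) into a ring A styrene and a B–C aryl bromide, joined late by a Heck reaction. The key step exploits the C2–C3 bond of ring A, which links the O-benzylic carbon C2 (bearing O1 and the 4-hydroxyphenyl group) to the diarylmethine C3 at C3a: a diaryl carbene at C3 inserts into a C–H bond of the O–CH2–aryl ether on C7a. One flask turns a hydrazone into the diazo compound, closes ring A, forms C2–C3 and sets both stereocentres trans. The precursor is the hydrazone of a 2-(4-methoxybenzyloxy)benzophenone. Rings C and B close the same way.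

Key step: step 6

Ring labels: ring A is the 7-hydroxy dihydrobenzofuran carrying the stilbene at C5; ring B is the dihydrobenzofuran carrying the stilbene at C6; ring C is the 6-hydroxy dihydrobenzofuran bonded through C4 to C3 of ring B. The target is 2S,3S in ring A, 2R,3R in ring B and 2S,3S in ring C, all three rings trans.

Assumption: Rh2(S-PTAD)4 (PTAD = N-phthaloyl-1-adamantylglycinate) is taken to give the 3S sense needed in ring A; if a pilot run on 8 shows the opposite sense, the catalyst is replaced by its enantiomer in step 6. Steps 14 and 19 each use whichever catalyst enantiomer delivers the drawn product.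

**Ring A fragment**

Step 1
Reactants: 1 5-bromo-2-hydroxy-3-methoxybenzaldehyde; 2 4-methoxybenzyl chloride
Product: 3 5-bromo-3-methoxy-2-(4-methoxybenzyloxy)benzaldehyde
Conditions: K2CO3, KI (cat.), DMF, 60 °C
Reagents that add atoms: none
Why: Williamson ether synthesis: the phenoxide of 1 displaces chloride from the benzylic halide in an SN2 reaction, and K2CO3 touches neither the aldehyde nor the aryl bromide.

Step 2
Reactants: 4 1-bromo-3,5-dimethoxybenzene
Product: 5 3,5-dimethoxyphenylmagnesium bromide (THF solution, titrated, kept under argon, one batch divided between steps 3 and 11)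
Conditions: Mg turnings, I2 (cat.), THF, reflux
Reagents that add atoms: magnesium, [Mg]
Why: Grignard reagent formation by oxidative insertion of magnesium into the aryl C–Br bond; the two methoxy groups are inert, and the solution should be stable enough to serve both carbonyl additions.

Step 3
Reactants: 3 5-bromo-3-methoxy-2-(4-methoxybenzyloxy)benzaldehyde; 5 3,5-dimethoxyphenylmagnesium bromide
Product: 6 [5-bromo-3-methoxy-2-(4-methoxybenzyloxy)phenyl](3,5-dimethoxyphenyl)methanol
Conditions: 5 (1.2 equiv), THF, 0 °C to rt; aq NH4Cl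
Reagents that add atoms: none
Why: Grignard addition: the arylmagnesium bromide adds to the aldehyde carbonyl faster than it can exchange with the aryl bromide of 3, and the racemic carbinol centre is removed in step 4.

Step 4
Reactants: 6 [5-bromo-3-methoxy-2-(4-methoxybenzyloxy)phenyl](3,5-dimethoxyphenyl)methanol
Product: 7 [5-bromo-3-methoxy-2-(4-methoxybenzyloxy)phenyl](3,5-dimethoxyphenyl)methanone
Conditions: Dess–Martin periodinane, CH2Cl2, 0 °C to rt
Reagents that add atoms: none
Why: Dess–Martin oxidation of the secondary diaryl carbinol to the benzophenone under neutral conditions that leave the 4-methoxybenzyl ether, the methyl ethers and the bromide untouched.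

Step 5
Reactants: 7 [5-bromo-3-methoxy-2-(4-methoxybenzyloxy)phenyl](3,5-dimethoxyphenyl)methanone
Product: 8 [5-bromo-3-methoxy-2-(4-methoxybenzyloxy)phenyl](3,5-dimethoxyphenyl)methanone hydrazone
Conditions: N2H4·H2O (10 equiv), AcOH (cat.), EtOH, 80 °C
Reagents that add atoms: hydrazine (as monohydrate), NN
Why: Acid-catalysed hydrazone formation: excess hydrazine condenses with the ketone, which carries only one ortho substituent, and the excess suppresses azine formation; both hydrazone geometries give the same diazo compound.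

Step 6
Reactants: 8 [5-bromo-3-methoxy-2-(4-methoxybenzyloxy)phenyl](3,5-dimethoxyphenyl)methanone hydrazone
Product: 11 (2S,3S)-5-bromo-3-(3,5-dimethoxyphenyl)-7-methoxy-2-(4-methoxyphenyl)-2,3-dihydrobenzofuran, via diazo compound 9 (not isolated), via cis isomer 10 (not isolated)
Conditions: MnO2 (activated), CH2Cl2, 0 °C to rt, filter; Rh2(S-PTAD)4 (1 mol %), CH2Cl2, 0 °C to rt; then CF3CO2H (0.5 equiv), same flask, 0 °C, short contact
Reagents that add atoms: none
Why: MnO2 dehydrogenates the hydrazone to diaryldiazomethane 9, which loses N2 on the chiral dirhodium tetracarboxylate to give a rhodium diaryl carbene at the future C3; the carbene takes a hydride from the ether CH2, which is activated by oxygen and by the 4-methoxyphenyl group, and the resulting ion pair collapses to the C2–C3 bond (a formal insertion through a three-centre transition state). The closest known reaction type is the dirhodium-catalysed enantioselective intramolecular C–H insertion of diaryl carbenes into benzylic ethers, which gives 2,3-diaryl-2,3-dihydrobenzofurans. Ring A closes as a five-membered ring by C–C bond formation between the carbene carbon and the ether carbon, because only the atoms carbene C, C3a, C7a, O1 and CH2 stand in the required 1,5 relationship. C3 is set by the chiral ligand sphere of the catalyst, which tells the two faces of the carbene apart, whereas C2 arrives cis (10) and is then placed trans to C3 under thermodynamic control, the acid reversibly ionising O1–C2 to the 4-methoxybenzylic cation. The step needs site selectivity for the ether CH2 over azine formation and enantiofacial selectivity at the carbene; the intramolecular geometry, the hydridic doubly activated CH2 and the single ortho substituent on the carbene-bearing ring secure both. The acid contact is kept short and cold so that the cation recloses through oxygen and is not deprotonated at C3, which would erase the catalyst-set centre.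

Step 7
Reactants: 11 (2S,3S)-5-bromo-3-(3,5-dimethoxyphenyl)-7-methoxy-2-(4-methoxyphenyl)-2,3-dihydrobenzofuran; 12 potassium vinyltrifluoroborate
Product: 13 (2S,3S)-3-(3,5-dimethoxyphenyl)-5-ethenyl-7-methoxy-2-(4-methoxyphenyl)-2,3-dihydrobenzofuran
Conditions: PdCl2(dppf)·CH2Cl2 (3 mol %), Cs2CO3, THF/H2O 9:1, 80 °C
Reagents that add atoms: none
Why: Suzuki–Miyaura coupling of the aryl bromide with the vinyltrifluoroborate; the basic medium cannot ionise the O1–C2 bond, so both stereocentres are retained.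

**Ring C**

Step 8
Reactants: 4 1-bromo-3,5-dimethoxybenzene
Product: 15 2-bromo-4,6-dimethoxybenzaldehyde, via iminium chloride 14 (not isolated)
Conditions: POCl3, DMF, 0 to 90 °C; then ice-water
Reagents that add atoms: N,N-dimethylformamide, CN(C)C=O; water, O
Why: Vilsmeier–Haack formylation: the chloroiminium ion substitutes the ring para to one methoxy group and ortho to the other, next to bromine, because the position between the two methoxy groups is more hindered, and water hydrolyses iminium 14 to the aldehyde.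

Step 9
Reactants: 15 2-bromo-4,6-dimethoxybenzaldehyde
Product: 16 2-bromo-6-hydroxy-4-methoxybenzaldehyde
Conditions: BCl3 (1.5 equiv), CH2Cl2, −78 to 0 °C; then H2O
Reagents that add atoms: none
Why: Chelation-controlled Lewis-acid ether cleavage: BCl3 bound to the aldehyde oxygen reaches only the ortho methoxy group through a six-membered chelate, so the para methoxy group survives.

Step 10
Reactants: 16 2-bromo-6-hydroxy-4-methoxybenzaldehyde; 2 4-methoxybenzyl chloride
Product: 17 2-bromo-4-methoxy-6-(4-methoxybenzyloxy)benzaldehyde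
Conditions: K2CO3, KI (cat.), DMF, 60 °C
Reagents that add atoms: none
Why: Williamson ether synthesis as in step 1; the hydrogen-bonded ortho phenol is alkylated cleanly in DMF.

Step 11
Reactants: 17 2-bromo-4-methoxy-6-(4-methoxybenzyloxy)benzaldehyde; 5 3,5-dimethoxyphenylmagnesium bromide
Product: 18 [2-bromo-4-methoxy-6-(4-methoxybenzyloxy)phenyl](3,5-dimethoxyphenyl)methanol
Conditions: 5 (1.3 equiv, second portion of the solution from step 2), THF, 0 °C to rt; aq NH4Cl
Reagents that add atoms: none
Why: Grignard addition to the aldehyde, whose formyl group stays accessible between the two ortho substituents; an arylmagnesium halide does not exchange with the aryl bromide, and the carbinol centre is removed in step 12.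

Step 12
Reactants: 18 [2-bromo-4-methoxy-6-(4-methoxybenzyloxy)phenyl](3,5-dimethoxyphenyl)methanol
Product: 19 [2-bromo-4-methoxy-6-(4-methoxybenzyloxy)phenyl](3,5-dimethoxyphenyl)methanone
Conditions: Dess–Martin periodinane, CH2Cl2, 0 °C to rt
Reagents that add atoms: none
Why: Dess–Martin oxidation, which proceeds by ligand exchange at iodine on the hydroxyl group and is therefore tolerant of the two ortho substituents.

Step 13
Reactants: 19 [2-bromo-4-methoxy-6-(4-methoxybenzyloxy)phenyl](3,5-dimethoxyphenyl)methanone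
Product: 20 [2-bromo-4-methoxy-6-(4-methoxybenzyloxy)phenyl](3,5-dimethoxyphenyl)methanone hydrazone
Conditions: N2H4·H2O (20 equiv), AcOH (cat.), n-BuOH, 110 °C, sealed tube
Reagents that add atoms: hydrazine (as monohydrate), NN
Why: Hydrazone formation under forcing conditions: hydrazine is a small alpha-effect nucleophile and in large excess at 110 °C should condense even with this ketone shielded by bromine and the ether, while the temperature stays below that needed to displace the unactivated ortho bromine (indazole formation).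

Step 14
Reactants: 20 [2-bromo-4-methoxy-6-(4-methoxybenzyloxy)phenyl](3,5-dimethoxyphenyl)methanone hydrazone
Product: 23 (2S,3S)-4-bromo-3-(3,5-dimethoxyphenyl)-6-methoxy-2-(4-methoxyphenyl)-2,3-dihydrobenzofuran, via diazo compound 21 (not isolated), via cis isomer 22 (not isolated)
Conditions: MnO2 (activated), CH2Cl2, 0 °C to rt, filter; Rh2(PTAD)4 (2 mol %, enantiomer giving the 3S product), CH2Cl2, 0 °C to rt; then CF3CO2H (0.5 equiv), same flask, 0 °C, short contact
Reagents that add atoms: none
Why: Same reaction type as step 6 (dirhodium-catalysed 1,5 C–H insertion of a diaryl carbene into the benzylic ether, then acid equilibration of C2): the two ortho substituents twist the carbene-bearing ring, which keeps the OCH2 group over the carbene carbon and disfavours azine formation, C3 is set by the chiral catalyst, and C2 is set trans by thermodynamic control.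

**Ring B and the B–C bromide**

Step 15
Reactants: 24 4-bromo-2-hydroxybenzaldehyde; 2 4-methoxybenzyl chloride
Product: 25 4-bromo-2-(4-methoxybenzyloxy)benzaldehyde
Conditions: K2CO3, KI (cat.), DMF, 60 °C
Reagents that add atoms: none
Why: Williamson ether synthesis as in step 1.

Step 16
Reactants: 23 (2S,3S)-4-bromo-3-(3,5-dimethoxyphenyl)-6-methoxy-2-(4-methoxyphenyl)-2,3-dihydrobenzofuran; 25 4-bromo-2-(4-methoxybenzyloxy)benzaldehyde
Product: 27 [4-bromo-2-(4-methoxybenzyloxy)phenyl][(2S,3S)-3-(3,5-dimethoxyphenyl)-6-methoxy-2-(4-methoxyphenyl)-2,3-dihydrobenzofuran-4-yl]methanol, via aryllithium 26 (not isolated)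
Conditions: n-BuLi (1.05 equiv), THF, −78 °C; cannulated into 25, THF, −78 °C; aq NH4Cl
Reagents that add atoms: none
Why: Bromine–lithium exchange followed by 1,2-addition to the aldehyde: exchange at −78 °C is faster than deprotonation of the benzhydrylic C3–H, inverse addition lets the aryllithium meet excess aldehyde so that carbonyl addition outruns exchange with the bromide of 25, and the two carbinol epimers converge in step 17.

Step 17
Reactants: 27 [4-bromo-2-(4-methoxybenzyloxy)phenyl][(2S,3S)-3-(3,5-dimethoxyphenyl)-6-methoxy-2-(4-methoxyphenyl)-2,3-dihydrobenzofuran-4-yl]methanol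
Product: 28 [4-bromo-2-(4-methoxybenzyloxy)phenyl][(2S,3S)-3-(3,5-dimethoxyphenyl)-6-methoxy-2-(4-methoxyphenyl)-2,3-dihydrobenzofuran-4-yl]methanone
Conditions: Dess–Martin periodinane, CH2Cl2, 0 °C to rt
Reagents that add atoms: none
Why: Dess–Martin oxidation of both carbinol epimers to one ketone; the neutral conditions leave the trans ring C and its acid-labile O1–C2 bond intact.

Step 18
Reactants: 28 [4-bromo-2-(4-methoxybenzyloxy)phenyl][(2S,3S)-3-(3,5-dimethoxyphenyl)-6-methoxy-2-(4-methoxyphenyl)-2,3-dihydrobenzofuran-4-yl]methanone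
Product: 29 [4-bromo-2-(4-methoxybenzyloxy)phenyl][(2S,3S)-3-(3,5-dimethoxyphenyl)-6-methoxy-2-(4-methoxyphenyl)-2,3-dihydrobenzofuran-4-yl]methanone hydrazone
Conditions: N2H4·H2O (20 equiv), AcOH (cat.), n-BuOH, 110 °C, sealed tube
Reagents that add atoms: hydrazine (as monohydrate), NN
Why: Hydrazone formation: each ring at the carbonyl carries a single ortho substituent, so excess hydrazine at 110 °C should condense, and the weakly acidic medium can at most re-equilibrate ring C to the trans form it already has.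

Step 19
Reactants: 29 [4-bromo-2-(4-methoxybenzyloxy)phenyl][(2S,3S)-3-(3,5-dimethoxyphenyl)-6-methoxy-2-(4-methoxyphenyl)-2,3-dihydrobenzofuran-4-yl]methanone hydrazone
Product: 32 (2R,3R)-6-bromo-3-[(2S,3S)-3-(3,5-dimethoxyphenyl)-6-methoxy-2-(4-methoxyphenyl)-2,3-dihydrobenzofuran-4-yl]-2-(4-methoxyphenyl)-2,3-dihydrobenzofuran, via diazo compound 30 (not isolated), via cis isomer 31 (not isolated)
Conditions: MnO2 (activated), CH2Cl2, 0 °C to rt, filter; Rh2(PTAD)4 (2 mol %, enantiomer giving 3R in ring B), CH2Cl2, 0 °C to rt; then CF3CO2H (0.5 equiv), same flask, 0 °C, short contact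
Reagents that add atoms: none
Why: Same reaction type as step 6: the carbene at C3 takes a hydride from the ether CH2 on C7a and closes C2–C3 under catalyst control, the brief acid treatment then places C2 trans (the phenol oxygen recloses the five-membered ring faster than the 3,5-dimethoxyphenyl group of ring C can attack the cation), and any ring B isomer from imperfect facial control is a diastereomer of 32 and is removed by chromatography.

**Union and deprotection**

Step 20
Reactants: 32 (2R,3R)-6-bromo-3-[(2S,3S)-3-(3,5-dimethoxyphenyl)-6-methoxy-2-(4-methoxyphenyl)-2,3-dihydrobenzofuran-4-yl]-2-(4-methoxyphenyl)-2,3-dihydrobenzofuran; 13 (2S,3S)-3-(3,5-dimethoxyphenyl)-5-ethenyl-7-methoxy-2-(4-methoxyphenyl)-2,3-dihydrobenzofuran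
Product: 33 nona-O-methyl ether of the target (E-stilbene from C5 of ring A to C6 of ring B; full name in the compound list)
Conditions: Pd(OAc)2 (5 mol %), P(o-tol)3 (12 mol %), Et3N, DMF, 100 °C
Reagents that add atoms: none
Why: Mizoroki–Heck reaction: oxidative addition of the aryl bromide to zerovalent palladium, syn insertion of the terminal alkene with the aryl group going to the unsubstituted carbon, and syn beta-hydride elimination give the E-stilbene, and the amine base leaves all six stereocentres untouched.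

Step 21
Reactants: 33 nona-O-methyl ether of the target
Product: 34 target CNP0265934.1
Conditions: BBr3 (20 equiv), CH2Cl2, −78 °C to rt; then H2O, 0 °C
Reagents that add atoms: none
Why: Lewis-acid cleavage of all nine aryl methyl ethers by BBr3 (aryloxyborane formation, then demethylation by bromide), a standard last step for permethylated oligostilbenes; any reversible opening of an O1–C2 bond returns to the trans ring, so the six stereocentres are kept.

**Compound list**

1 | 5-bromo-2-hydroxy-3-methoxybenzaldehyde | O=Cc1cc(Br)cc(OC)c1O | starting material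
2 | 4-methoxybenzyl chloride | COc1ccc(CCl)cc1 | starting material
3 | 5-bromo-3-methoxy-2-(4-methoxybenzyloxy)benzaldehyde | O=Cc1cc(Br)cc(OC)c1OCc1ccc(OC)cc1 | intermediate
4 | 1-bromo-3,5-dimethoxybenzene | COc1cc(Br)cc(OC)c1 | starting material
5 | 3,5-dimethoxyphenylmagnesium bromide (THF solution) | COc1cc([Mg]Br)cc(OC)c1 | intermediate
6 | [5-bromo-3-methoxy-2-(4-methoxybenzyloxy)phenyl](3,5-dimethoxyphenyl)methanol (racemic) | OC(c1cc(OC)cc(OC)c1)c1cc(Br)cc(OC)c1OCc1ccc(OC)cc1 | intermediate
7 | [5-bromo-3-methoxy-2-(4-methoxybenzyloxy)phenyl](3,5-dimethoxyphenyl)methanone | O=C(c1cc(OC)cc(OC)c1)c1cc(Br)cc(OC)c1OCc1ccc(OC)cc1 | intermediate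
8 | hydrazone of 7 (both C=N geometries) | NN=C(c1cc(OC)cc(OC)c1)c1cc(Br)cc(OC)c1OCc1ccc(OC)cc1 | intermediate
9 | 5-bromo-1-[diazo(3,5-dimethoxyphenyl)methyl]-3-methoxy-2-(4-methoxybenzyloxy)benzene | [N-]=[N+]=C(c1cc(OC)cc(OC)c1)c1cc(Br)cc(OC)c1OCc1ccc(OC)cc1 | intermediate
10 | (2R,3S)-5-bromo-3-(3,5-dimethoxyphenyl)-7-methoxy-2-(4-methoxyphenyl)-2,3-dihydrobenzofuran (cis) | COc1ccc([C@@H]2Oc3c(OC)cc(Br)cc3[C@@H]2c2cc(OC)cc(OC)c2)cc1 | intermediate
11 | (2S,3S)-5-bromo-3-(3,5-dimethoxyphenyl)-7-methoxy-2-(4-methoxyphenyl)-2,3-dihydrobenzofuran (trans) | COc1ccc([C@H]2Oc3c(OC)cc(Br)cc3[C@@H]2c2cc(OC)cc(OC)c2)cc1 | intermediate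
12 | potassium vinyltrifluoroborate | C=C[B-](F)(F)F.[K+] | starting material
13 | (2S,3S)-3-(3,5-dimethoxyphenyl)-5-ethenyl-7-methoxy-2-(4-methoxyphenyl)-2,3-dihydrobenzofuran | COc1ccc([C@H]2Oc3c(OC)cc(C=C)cc3[C@@H]2c2cc(OC)cc(OC)c2)cc1 | intermediate
14 | N-[(2-bromo-4,6-dimethoxyphenyl)methylidene]-N-methylmethanaminium chloride | C[N+](C)=Cc1c(Br)cc(OC)cc1OC.[Cl-] | intermediate
15 | 2-bromo-4,6-dimethoxybenzaldehyde | O=Cc1c(Br)cc(OC)cc1OC | intermediate
16 | 2-bromo-6-hydroxy-4-methoxybenzaldehyde | O=Cc1c(O)cc(OC)cc1Br | intermediate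
17 | 2-bromo-4-methoxy-6-(4-methoxybenzyloxy)benzaldehyde | O=Cc1c(Br)cc(OC)cc1OCc1ccc(OC)cc1 | intermediate
18 | [2-bromo-4-methoxy-6-(4-methoxybenzyloxy)phenyl](3,5-dimethoxyphenyl)methanol (racemic) | OC(c1cc(OC)cc(OC)c1)c1c(Br)cc(OC)cc1OCc1ccc(OC)cc1 | intermediate
19 | [2-bromo-4-methoxy-6-(4-methoxybenzyloxy)phenyl](3,5-dimethoxyphenyl)methanone | O=C(c1cc(OC)cc(OC)c1)c1c(Br)cc(OC)cc1OCc1ccc(OC)cc1 | intermediate
20 | hydrazone of 19 (both C=N geometries) | NN=C(c1cc(OC)cc(OC)c1)c1c(Br)cc(OC)cc1OCc1ccc(OC)cc1 | intermediate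
21 | 1-bromo-2-[diazo(3,5-dimethoxyphenyl)methyl]-5-methoxy-3-(4-methoxybenzyloxy)benzene | [N-]=[N+]=C(c1cc(OC)cc(OC)c1)c1c(Br)cc(OC)cc1OCc1ccc(OC)cc1 | intermediate
22 | (2R,3S)-4-bromo-3-(3,5-dimethoxyphenyl)-6-methoxy-2-(4-methoxyphenyl)-2,3-dihydrobenzofuran (cis) | COc1ccc([C@@H]2Oc3cc(OC)cc(Br)c3[C@@H]2c2cc(OC)cc(OC)c2)cc1 | intermediate
23 | (2S,3S)-4-bromo-3-(3,5-dimethoxyphenyl)-6-methoxy-2-(4-methoxyphenyl)-2,3-dihydrobenzofuran (trans) | COc1ccc([C@H]2Oc3cc(OC)cc(Br)c3[C@@H]2c2cc(OC)cc(OC)c2)cc1 | intermediate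
24 | 4-bromo-2-hydroxybenzaldehyde | O=Cc1ccc(Br)cc1O | starting material
25 | 4-bromo-2-(4-methoxybenzyloxy)benzaldehyde | O=Cc1ccc(Br)cc1OCc1ccc(OC)cc1 | intermediate
26 | [(2S,3S)-3-(3,5-dimethoxyphenyl)-6-methoxy-2-(4-methoxyphenyl)-2,3-dihydrobenzofuran-4-yl]lithium | COc1ccc([C@H]2Oc3cc(OC)cc([Li])c3[C@@H]2c2cc(OC)cc(OC)c2)cc1 | intermediate
27 | [4-bromo-2-(4-methoxybenzyloxy)phenyl][(2S,3S)-3-(3,5-dimethoxyphenyl)-6-methoxy-2-(4-methoxyphenyl)-2,3-dihydrobenzofuran-4-yl]methanol (both carbinol epimers) | COc1ccc([C@H]2Oc3cc(OC)cc(C(O)c4ccc(Br)cc4OCc4ccc(OC)cc4)c3[C@@H]2c2cc(OC)cc(OC)c2)cc1 | intermediate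
28 | [4-bromo-2-(4-methoxybenzyloxy)phenyl][(2S,3S)-3-(3,5-dimethoxyphenyl)-6-methoxy-2-(4-methoxyphenyl)-2,3-dihydrobenzofuran-4-yl]methanone | COc1ccc([C@H]2Oc3cc(OC)cc(C(=O)c4ccc(Br)cc4OCc4ccc(OC)cc4)c3[C@@H]2c2cc(OC)cc(OC)c2)cc1 | intermediate
29 | hydrazone of 28 (both C=N geometries) | COc1ccc([C@H]2Oc3cc(OC)cc(C(=NN)c4ccc(Br)cc4OCc4ccc(OC)cc4)c3[C@@H]2c2cc(OC)cc(OC)c2)cc1 | intermediate
30 | (2S,3S)-4-{[4-bromo-2-(4-methoxybenzyloxy)phenyl](diazo)methyl}-3-(3,5-dimethoxyphenyl)-6-methoxy-2-(4-methoxyphenyl)-2,3-dihydrobenzofuran | COc1ccc([C@H]2Oc3cc(OC)cc(C(=[N+]=[N-])c4ccc(Br)cc4OCc4ccc(OC)cc4)c3[C@@H]2c2cc(OC)cc(OC)c2)cc1 | intermediate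
31 | (2S,3R)-6-bromo-3-[(2S,3S)-3-(3,5-dimethoxyphenyl)-6-methoxy-2-(4-methoxyphenyl)-2,3-dihydrobenzofuran-4-yl]-2-(4-methoxyphenyl)-2,3-dihydrobenzofuran (ring B cis) | Brc1ccc2c(c1)O[C@H](c1ccc(OC)cc1)[C@@H]2c1cc(OC)cc2c1[C@H](c1cc(OC)cc(OC)c1)[C@@H](c1ccc(OC)cc1)O2 | intermediate
32 | (2R,3R)-6-bromo-3-[(2S,3S)-3-(3,5-dimethoxyphenyl)-6-methoxy-2-(4-methoxyphenyl)-2,3-dihydrobenzofuran-4-yl]-2-(4-methoxyphenyl)-2,3-dihydrobenzofuran (ring B trans) | Brc1ccc2c(c1)O[C@@H](c1ccc(OC)cc1)[C@@H]2c1cc(OC)cc2c1[C@H](c1cc(OC)cc(OC)c1)[C@@H](c1ccc(OC)cc1)O2 | intermediate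
33 | (2S,3S)-3-(3,5-dimethoxyphenyl)-5-[(E)-2-{(2R,3R)-3-[(2S,3S)-3-(3,5-dimethoxyphenyl)-6-methoxy-2-(4-methoxyphenyl)-2,3-dihydrobenzofuran-4-yl]-2-(4-methoxyphenyl)-2,3-dihydrobenzofuran-6-yl}ethenyl]-7-methoxy-2-(4-methoxyphenyl)-2,3-dihydrobenzofuran | COc1ccc([C@H]2Oc3c(OC)cc(/C=C/c4ccc5c(c4)O[C@@H](c4ccc(OC)cc4)[C@@H]5c4cc(OC)cc5c4[C@H](c4cc(OC)cc(OC)c4)[C@@H](c4ccc(OC)cc4)O5)cc3[C@@H]2c2cc(OC)cc(OC)c2)cc1 | intermediate
34 | (2S,3S)-3-(3,5-dihydroxyphenyl)-5-[(E)-2-{(2R,3R)-3-[(2S,3S)-3-(3,5-dihydroxyphenyl)-6-hydroxy-2-(4-hydroxyphenyl)-2,3-dihydrobenzofuran-4-yl]-2-(4-hydroxyphenyl)-2,3-dihydrobenzofuran-6-yl}ethenyl]-2-(4-hydroxyphenyl)-2,3-dihydrobenzofuran-7-ol | Oc1ccc([C@H]2Oc3c(O)cc(/C=C/c4ccc5c(c4)O[C@@H](c4ccc(O)cc4)[C@@H]5c4cc(O)cc5c4[C@H](c4cc(O)cc(O)c4)[C@@H](c4ccc(O)cc4)O5)cc3[C@@H]2c2cc(O)cc(O)c2)cc1 | target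

Total step count: 21.
Longest linear sequence: 13 steps (4 to 34 through steps 8–14 and 16–21).

**Steps most likely to fail**

Step 19 (closure of ring B). The carbene at C3 of ring B sits next to the enantiopure, ortho-substituted ring C. Facial selection by the catalyst may be overridden by the substrate (mismatched pairing), and the carbene may be diverted into attack on the neighbouring 3,5-dimethoxyphenyl ring instead of taking the hydride from the ether CH2. The fallback sets out from ketone 28 and comes back at 32, closing O1–C2 by an ionic route instead of C2–C3. Ketone 28 is methylenated with trimethylsulfonium iodide and KOt-Bu (Corey–Chaykovsky) to the 2,2-diaryloxirane F1. ZnI2 rearranges this (Meinwald) to the diarylacetaldehyde F2, and 4-methoxyphenylmagnesium bromide gives the triarylethanol F3. CF3CO2H with anisole ionises F3 to the 4-methoxybenzylic cation, which the ether oxygen captures with loss of its 4-methoxybenzyl group, closing ring B trans under thermodynamic control. C3 of ring B is not controlled here, so 32 should form together with its ring B isomer F4. The two are diastereomers because ring C is a single enantiomer, and they are separated by chromatography.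

Step 14 (closure of ring C). The carbene carbon lies between two ortho substituents, bromine and the ether. Nitrogen loss and insertion may be slow enough for azine or ketone formation to compete, the twisted ring may blur the enantiofacial discrimination, and the bromine lone pair may trap the carbene. The fallback sets out from ketone 19 and comes back at 23 by the same ionic logic. Corey–Chaykovsky methylenation gives the oxirane F5, Meinwald rearrangement with ZnI2 gives the diarylacetaldehyde F6, and 4-methoxyphenylmagnesium bromide gives the triarylethanol F7. CF3CO2H with anisole closes the trans ring, here as the racemate. The racemate is resolved by preparative chromatography on a chiral stationary phase into 23 and its enantiomer F8, which is discarded.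

Step 13 (hydrazone of the di-ortho-substituted ketone). The condensation may stall because bromine and the ether shield the carbonyl carbon, and prolonged heating invites displacement of the ortho bromine by the hydrazone nitrogen. The fallback sets out from aldehyde 17 and comes back at hydrazone 20 without any attack on a ketone carbonyl. I2 in aqueous NH3 and THF converts 17 into the benzonitrile F9. Grignard reagent 5 (CuBr cat., THF, reflux, then MeOH) adds to the linear, unhindered nitrile to give the N–H ketimine F10. N2H4·H2O with a catalytic amount of hydrazine dihydrochloride in EtOH at 80 °C exchanges the imine nitrogen for hydrazine (transimination with loss of ammonia), the established way to hydrazones of hindered ketones.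

Further compounds
F1 | step 19 | 2-[4-bromo-2-(4-methoxybenzyloxy)phenyl]-2-[(2S,3S)-3-(3,5-dimethoxyphenyl)-6-methoxy-2-(4-methoxyphenyl)-2,3-dihydrobenzofuran-4-yl]oxirane (both epimers) | COc1ccc([C@H]2Oc3cc(OC)cc(C4(c5ccc(Br)cc5OCc5ccc(OC)cc5)CO4)c3[C@@H]2c2cc(OC)cc(OC)c2)cc1
F2 | step 19 | 2-[4-bromo-2-(4-methoxybenzyloxy)phenyl]-2-[(2S,3S)-3-(3,5-dimethoxyphenyl)-6-methoxy-2-(4-methoxyphenyl)-2,3-dihydrobenzofuran-4-yl]acetaldehyde (both epimers) | COc1ccc([C@H]2Oc3cc(OC)cc(C(C=O)c4ccc(Br)cc4OCc4ccc(OC)cc4)c3[C@@H]2c2cc(OC)cc(OC)c2)cc1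
F3 | step 19 | 2-[4-bromo-2-(4-methoxybenzyloxy)phenyl]-2-[(2S,3S)-3-(3,5-dimethoxyphenyl)-6-methoxy-2-(4-methoxyphenyl)-2,3-dihydrobenzofuran-4-yl]-1-(4-methoxyphenyl)ethanol (diastereomer mixture) | COc1ccc([C@H]2Oc3cc(OC)cc(C(C(O)c4ccc(OC)cc4)c4ccc(Br)cc4OCc4ccc(OC)cc4)c3[C@@H]2c2cc(OC)cc(OC)c2)cc1
F4 | step 19 | (2S,3S)-6-bromo-3-[(2S,3S)-3-(3,5-dimethoxyphenyl)-6-methoxy-2-(4-methoxyphenyl)-2,3-dihydrobenzofuran-4-yl]-2-(4-methoxyphenyl)-2,3-dihydrobenzofuran (ring B isomer of 32) | Brc1ccc2c(c1)O[C@H](c1ccc(OC)cc1)[C@H]2c1cc(OC)cc2c1[C@H](c1cc(OC)cc(OC)c1)[C@@H](c1ccc(OC)cc1)O2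
F5 | step 14 | 2-[2-bromo-4-methoxy-6-(4-methoxybenzyloxy)phenyl]-2-(3,5-dimethoxyphenyl)oxirane (racemic) | COc1cc(OC)cc(C2(CO2)c2c(Br)cc(OC)cc2OCc2ccc(OC)cc2)c1
F6 | step 14 | 2-[2-bromo-4-methoxy-6-(4-methoxybenzyloxy)phenyl]-2-(3,5-dimethoxyphenyl)acetaldehyde (racemic) | O=CC(c1cc(OC)cc(OC)c1)c1c(Br)cc(OC)cc1OCc1ccc(OC)cc1
F7 | step 14 | 2-[2-bromo-4-methoxy-6-(4-methoxybenzyloxy)phenyl]-2-(3,5-dimethoxyphenyl)-1-(4-methoxyphenyl)ethanol (diastereomer mixture, racemic) | OC(c1ccc(OC)cc1)C(c1cc(OC)cc(OC)c1)c1c(Br)cc(OC)cc1OCc1ccc(OC)cc1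
F8 | step 14 | (2R,3R)-4-bromo-3-(3,5-dimethoxyphenyl)-6-methoxy-2-(4-methoxyphenyl)-2,3-dihydrobenzofuran (enantiomer of 23) | COc1ccc([C@@H]2Oc3cc(OC)cc(Br)c3[C@H]2c2cc(OC)cc(OC)c2)cc1
F9 | step 13 | 2-bromo-4-methoxy-6-(4-methoxybenzyloxy)benzonitrile | N#Cc1c(Br)cc(OC)cc1OCc1ccc(OC)cc1
F10 | step 13 | [2-bromo-4-methoxy-6-(4-methoxybenzyloxy)phenyl](3,5-dimethoxyphenyl)methanimine | N=C(c1cc(OC)cc(OC)c1)c1c(Br)cc(OC)cc1OCc1ccc(OC)cc1
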